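Readings and results are simulated from invented constants.

Solid G that leaves the G column has not always reacted.

| flask | G | E | remark | time |
|---|---|---|---|---|
| ash | 0.13 M | 0.18 M | run made earlier |  |
| maple | 0.30 M | 0.18 M | run made earlier |  |
| birch | 0.20 M | 0.27 M | run made earlier |  |
| flask | 0.20 M | 0.180 M |  | 20 h |

| run | time / h | G / % | D / % |
|---|---|---|---|
| ash | 2.00 | 37.9 | 16.9 |
| ash | 4.00 | 29.6 | 19.4 |
| ash | 10.0 | 28.6 | 19.1 |
| ash | 25.0 | 28.9 | 19.1 |
| maple | 6.00 | 69.3 | 8.4 |
| maple | 12.0 | 69.2 | 8.8 |
| maple | 20.0 | 69.1 | 8.2 |
| maple | 25.0 | 69.0 | 8.4 |
| birch | 6.00 | 51.2 | 14.7 |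
| birch | 12.0 | 51.0 | 14.9 |
| birch | 20.0 | 50.5 | 14.7 |
| birch | 25.0 | 51.1 | 15.1 |

(each reading ± 0.3 percentage points)

- solid, in amounts per volume of the solution: G
- at the start none of G is in solution
- what has only dissolved of G counts as not reacted
- the reaction counts as stopped when no species that holds the G changes by six tenths of a point or more over the second half of the time

- the state of affairs at 20 h: stopped, and by what, or still going (for what has run out or reacted, a solid counts together with what of it has only dissolved) (all of G has reacted / E has run out first / forward and back rates have come level / it is still moving)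
- part of the G that has turned into other species by 20 h (what has only dissolved does not count)
- D at 20 h, in percent of the G charged

Note for the bench. At the last reading of each earlier run the G and D readings leave a gap, and in molar terms it hardly moves from run to run: 0.0676 M in ash, 0.0678 M in maple, 0.0676 M in birch. This reckoning reads that gap as G that has only dissolved. Their mean is the dissolved ceiling, or solubility, 0.0677 M.

The flask therefore holds solid G under a solution at that ceiling, plus D. Do not add G. Maple's 0.30 M against ash's 0.13 M left D at 0.02520 M against 0.02483 M. Birch's extra E gave more, 0.03020 M. So this reckoning places the stop with E, the limiting reagent, and takes D as 0.0250 M.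

Ash is flat from 10.0 h, so at 20 h the flask should show D 12.5 %, dissolved G 33.8 % and solid G 53.7 %. Conversion equals D, since dissolved G does not count.

The forecast gives forward and back rates have come level, conversion 46.3 % and D 12.5 %: “This looks like equilibrium with solid G present”. Its D agrees with this reckoning; its conversion and ending differ.

At 20 h the flask gives: E has run out first, with 0 % of its charge left, conversion 12.4 %, D 12.4 %, solid G 53.6 % and J, the dissolved G, 34.0 %.

    2 E → L (k = 0.0667 /M/min)
    G ⇌ J, rate k2*(cs2 - [J]) while solid is left; crystals form when [J] > cs2 (solubility = 0.0680 M, k = 0.0247 /min)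
    J + E → D (k = 0.137 /M/min)
    E → Z (k = 0.0139 /min)

At 0.677 h the flask makes J 2.97 times faster than it uses it up, each step taken net. Dissolving has half its turnover done by 0.677 h, sooner than the 1.6 h half-life of J by the step with E at 0.677 h. With 0.80 M of G, the ceiling gives 8.46 % dissolved and the D amount gives 3.12 %. That neighbour holds J 8.50 % and D 3.11 %.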